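Ring A is disconnected at C1–C10 and C2–C3 (labdane numbering), so that C1–C2 becomes phenyl vinyl sulfone and everything else a monocyclic ring B ketone. In the key step an iron hydride converts the exocyclic C10=C20 methylene into the tertiary C10 radical, which adds to the sulfone; polar crossover and aldol closure onto one of two formyl groups on prochiral C4 then complete ring A. The step exploits the 1,3-relationship of quaternary C10 and carbinol C3 across C1–C2 in ring A and the C4 centre flanked by two carbonyl-level carbons (C3, C19). One operation forms both bonds, makes C20 the angular methyl and sets C10, C3 and C4; the sulfone is then removed reductively.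

Key step: step 10

Remark: atom labels C1–C20 follow labdane numbering throughout, also for the monocyclic precursors.
Assumption: the bisphosphine ligand in step 3 is used as the enantiomer that gives the R-configured allylation product; the sense of induction is to be established on the first run.

Step 1
Reactants: 1 2-methylcyclohex-2-en-1-one
Product: 2 (±)-2-methylcyclohex-2-en-1-ol
Conditions: NaBH4, CeCl3·7H2O, MeOH, 0 °C
Reagents that add atoms: none
Why: Luche reduction should give clean 1,2-reduction of the enone; the carbinol centre is formed racemic and is erased in step 3.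

Step 2
Reactants: 2 (±)-2-methylcyclohex-2-en-1-ol
Product: 3 (±)-methyl 2-methylcyclohex-2-en-1-yl carbonate
Conditions: ClCO2Me, pyridine, DMAP (cat.), CH2Cl2, 0 °C
Reagents that add atoms: methyl chloroformate, COC(=O)Cl
Why: O-acylation of the allylic alcohol installs a carbonate leaving group that later releases methoxide as the base in situ.

Step 3
Reactants: 3 (±)-methyl 2-methylcyclohex-2-en-1-yl carbonate; 4 dimethyl 2-methylpropanedioate
Product: 5 dimethyl 2-methyl-2-[(1R)-2-methylcyclohex-2-en-1-yl]propanedioate
Conditions: Pd2(dba)3·CHCl3 (2.5 mol %), DACH-phenyl ligand [trans-N,N'-bis(2-diphenylphosphinobenzoyl)cyclohexane-1,2-diamine] (7.5 mol %) of the handedness that delivers (R)-5, CH2Cl2, rt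
Reagents that add atoms: none
Why: Tsuji–Trost asymmetric allylic alkylation: ionisation gives a 2-methylcyclohexenyl–palladium cation with enantiotopic termini, and the chiral ligand pocket directs the methylmalonate anion to one terminus, which sets C5 as R (the enantiodetermining step of the route).

Step 4
Reactants: 5 dimethyl 2-methyl-2-[(1R)-2-methylcyclohex-2-en-1-yl]propanedioate
Product: 6 dimethyl 2-methyl-2-[(1R)-2-methyl-4-oxocyclohex-2-en-1-yl]propanedioate
Conditions: Rh2(cap)4 (dirhodium tetracaprolactamate, 1 mol %), t-BuOOH (5 equiv), K2CO3, CH2Cl2, rt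
Reagents that add atoms: tert-butyl hydroperoxide, CC(C)(C)OO
Why: Allylic C–H oxidation should convert the only allylic methylene (C8) into the enone carbonyl, because C5 is tertiary and shielded by the quaternary centre; the C5 stereocentre is not touched.

Step 5
Reactants: 6 dimethyl 2-methyl-2-[(1R)-2-methyl-4-oxocyclohex-2-en-1-yl]propanedioate
Product: 7 dimethyl 2-[(1S)-3-bromo-2-methyl-4-oxocyclohex-2-en-1-yl]-2-methylpropanedioate (same spatial arrangement; the descriptor changes with the priorities)
Conditions: Br2, CH2Cl2, 0 °C; then Et3N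
Reagents that add atoms: bromine, BrBr
Why: Bromination–dehydrobromination: bromine adds to the enone and triethylamine removes HBr through the acidic C9 proton, which gives the α-bromoenone without enolisation toward C5.

Step 6
Reactants: 7 dimethyl 2-[(1S)-3-bromo-2-methyl-4-oxocyclohex-2-en-1-yl]-2-methylpropanedioate; 8 2-methyl-2-vinyl-1,3-dioxolane
Product: 10 dimethyl 2-methyl-2-[(1R)-2-methyl-3-[2-(2-methyl-1,3-dioxolan-2-yl)ethyl]-4-oxocyclohex-2-en-1-yl]propanedioate, via alkylborane 9 (not isolated)
Conditions: 8, 9-BBN-H, THF, 0 °C to rt; then 7, PdCl2(dppf) (5 mol %), AsPh3, Cs2CO3, DMF/H2O, 50 °C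
Reagents that add atoms: 9-borabicyclo[3.3.1]nonane, B1C2CCCC1CCC2 (its atoms stay in intermediate 9 only)
Why: Anti-Markovnikov hydroboration of the vinyl ketal and B-alkyl Suzuki–Miyaura coupling with the α-bromoenone attach C11–C13 and C16 at C9 under a carbonate base that leaves C5 untouched.

Step 7
Reactants: 10 dimethyl 2-methyl-2-[(1R)-2-methyl-3-[2-(2-methyl-1,3-dioxolan-2-yl)ethyl]-4-oxocyclohex-2-en-1-yl]propanedioate
Product: 11 dimethyl 2-methyl-2-[(1R,3R)-2-methylidene-3-[2-(2-methyl-1,3-dioxolan-2-yl)ethyl]-4-oxocyclohexyl]propanedioate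
Conditions: KOt-Bu (3 equiv), t-BuOH/THF, rt; inverse quench into 10% aq AcOH, 0 °C
Reagents that add atoms: none
Why: Deconjugation by kinetic protonation of an extended dienolate: tert-butoxide removes a C20 proton (C5–H is shielded by the adjacent quaternary centre), and fast protonation at C9 from the face anti to the pseudoaxial C5 substituent should give the 2-methylidene ketone with the side chain cis to the C5 substituent (C9 R).

Step 8
Reactants: 11 dimethyl 2-methyl-2-[(1R,3R)-2-methylidene-3-[2-(2-methyl-1,3-dioxolan-2-yl)ethyl]-4-oxocyclohexyl]propanedioate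
Product: 12 2-[(1R,3R)-4-hydroxy-2-methylidene-3-[2-(2-methyl-1,3-dioxolan-2-yl)ethyl]cyclohexyl]-2-methylpropane-1,3-diol (mixture of C8 carbinol epimers)
Conditions: LiAlH4, THF, 0 °C
Reagents that add atoms: none
Why: Hydride reduction of the ketone and both esters removes the risk of re-conjugation; the new C8 carbinol centre is not controlled and is erased in step 9.

Step 9
Reactants: 12 2-[(1R,3R)-4-hydroxy-2-methylidene-3-[2-(2-methyl-1,3-dioxolan-2-yl)ethyl]cyclohexyl]-2-methylpropane-1,3-diol
Product: 13 2-methyl-2-[(1R,3R)-2-methylidene-3-[2-(2-methyl-1,3-dioxolan-2-yl)ethyl]-4-oxocyclohexyl]propanedial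
Conditions: Dess–Martin periodinane (4 equiv), NaHCO3, CH2Cl2, 0 °C to rt
Reagents that add atoms: none
Why: Buffered Dess–Martin oxidation of the three carbinols under non-basic conditions should give the β,γ-unsaturated ketone and the non-enolisable 2,2-disubstituted malonaldehyde without alkene migration or epimerisation at C9.

Step 10
Reactants: 13 2-methyl-2-[(1R,3R)-2-methylidene-3-[2-(2-methyl-1,3-dioxolan-2-yl)ethyl]-4-oxocyclohexyl]propanedial; 14 phenyl vinyl sulfone
Product: 15 3β-hydroxy-8-oxo-2α-(phenylsulfonyl)-13,13-(ethylenedioxy)-14,15,17-trinorlabdan-19-al (trans-decalin with β-methyl at C10, α-methyl and β-formyl at C4, C13 ketone as dioxolane)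
Conditions: Fe(acac)3 (30 mol %), Ph(i-PrO)SiH2 (2.5 equiv), 14 (3 equiv), THF, 0 °C to rt; aqueous NaHCO3 work-up
Reagents that add atoms: none
Why: Proposed new method: hydrogen-atom transfer from an iron hydride (from Fe(acac)3 and the silane) to C20 gives the tertiary C10 radical, which adds to phenyl vinyl sulfone (Giese addition, C1–C10); reduction of the α-sulfonyl radical by divalent iron gives a sulfonyl-stabilised carbanion that closes onto one formyl group (C2–C3), and the iron alkoxide is turned over by the silane in the aprotic medium. The closest known reaction type is the iron-hydride-initiated radical–polar crossover annulation of γ,δ-unsaturated aldehydes with enones and enals; here a vinyl sulfone takes the place of the unsaturated carbonyl partner so that the activating group can be removed afterwards. Ring A closes by a 6-exo-trig aldol-type addition through a chair. C10 is set by approach of the sulfone to the α-face, anti to the β-oriented branches on C5 and C9, which gives the trans ring fusion; C3 and C2 take equatorial hydroxyl and sulfonyl groups in that chair; C4 is set by the choice between the two diastereotopic formyl groups, the chair with equatorial methyl and axial formyl avoiding a 1,3-diaxial methyl–methyl contact with C20. The step needs hydrogen-atom transfer to the 1,1-disubstituted alkene only and closure onto an aldehyde instead of the C8 ketone; the first is secured by the absence of other alkenes, the second by the higher electrophilicity of the aldehyde and the chair six-membered closure against a strained five-membered bridge.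

Step 11
Reactants: 15 3β-hydroxy-8-oxo-2α-(phenylsulfonyl)-13,13-(ethylenedioxy)-14,15,17-trinorlabdan-19-al
Product: 16 3β-hydroxy-8-oxo-2α-(phenylsulfonyl)-13,13-(ethylenedioxy)-14,15,17-trinorlabdan-19-oic acid
Conditions: NaClO2, NaH2PO4, 2-methylbut-2-ene, t-BuOH/H2O, rt
Reagents that add atoms: sodium chlorite, [Na+].[O-]Cl=O
Why: Pinnick oxidation converts the hindered neopentyl C19 aldehyde into the acid without touching the secondary alcohol, ketone, sulfone or ketal.

Step 12
Reactants: 16 3β-hydroxy-8-oxo-2α-(phenylsulfonyl)-13,13-(ethylenedioxy)-14,15,17-trinorlabdan-19-oic acid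
Product: 17 3β-hydroxy-8-oxo-13,13-(ethylenedioxy)-14,15,17-trinorlabdan-19-oic acid
Conditions: Na(Hg) (6% Na), Na2HPO4, MeOH/THF, −20 °C
Reagents that add atoms: none
Why: Reductive desulfonylation (electron transfer, C–S cleavage, protonation by methanol) removes the activating group; the free β-hydroxyl is a poor leaving group, so protonation should win over Julia-type elimination, and an isolated ketone tolerates buffered amalgam at low temperature.

Step 13
Reactants: 17 3β-hydroxy-8-oxo-13,13-(ethylenedioxy)-14,15,17-trinorlabdan-19-oic acid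
Product: 19 3β-hydroxy-13-oxo-14,15-dinorlabd-8(17)-en-19-oic acid, via ketal alkene 18 (not isolated)
Conditions: Ph3PCH3Br, KOt-Bu (6 equiv each), THF, 0 °C to 60 °C; then 2 M HCl, THF, rt
Reagents that add atoms: methyltriphenylphosphonium bromide, C[P+](c1ccccc1)(c1ccccc1)c1ccccc1.[Br-]; water, O
Why: Wittig methylenation of the hindered C8 ketone with excess ylide (carboxylate and alkoxide are spectators), C9 equilibrating under the basic conditions to the equatorial β side chain, followed by acid hydrolysis of the dioxolane in the same flask.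

Step 14
Reactants: 19 3β-hydroxy-13-oxo-14,15-dinorlabd-8(17)-en-19-oic acid; 20 triethyl phosphonoacetate
Product: 21 15-ethyl hydrogen (13E)-3β-hydroxylabda-8(17),13-diene-15,19-dioate
Conditions: NaH (5 equiv), 20 (3 equiv), DME, 0 °C to 60 °C
Reagents that add atoms: none
Why: Horner–Wadsworth–Emmons olefination of the methyl ketone should favour the E-enoate (ester trans to the larger C12 chain); the minor Z isomer is removed by chromatography.

Step 15
Reactants: 21 15-ethyl hydrogen (13E)-3β-hydroxylabda-8(17),13-diene-15,19-dioate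
Product: 22 (13E)-3β-hydroxylabda-8(17),13-diene-15,19-dioic acid (3β-hydroxyagathic acid)
Conditions: LiOH, THF/MeOH/H2O, 50 °C; then aq HCl
Reagents that add atoms: lithium hydroxide, [Li+].[OH-]
Why: Saponification of the ethyl enoate; the C19 acid is present as its carboxylate, and a 3-hydroxyl β to a carboxylate does not undergo retro-aldol cleavage under these conditions.

Step 16
Reactants: 22 (13E)-3β-hydroxylabda-8(17),13-diene-15,19-dioic acid
Product: 23 3β-acetoxy-agathic acid
Conditions: Ac2O, pyridine, DMAP (cat.), rt; then H2O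
Reagents that add atoms: acetic anhydride, CC(=O)OC(C)=O
Why: DMAP-catalysed acetylation of the equatorial 3β-hydroxyl; mixed anhydrides formed at the two acids are hydrolysed on aqueous work-up, so no protecting group is needed.

Compound list
1 | 2-methylcyclohex-2-en-1-one | CC1=CCCCC1=O | starting material
2 | (±)-2-methylcyclohex-2-en-1-ol | CC1=CCCCC1O | intermediate
3 | (±)-methyl 2-methylcyclohex-2-en-1-yl carbonate | COC(=O)OC1CCCC=C1C | intermediate
4 | dimethyl 2-methylpropanedioate | COC(=O)C(C)C(=O)OC | starting material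
5 | dimethyl 2-methyl-2-[(1R)-2-methylcyclohex-2-en-1-yl]propanedioate | COC(=O)C(C)(C(=O)OC)[C@@H]1CCCC=C1C | intermediate
6 | dimethyl 2-methyl-2-[(1R)-2-methyl-4-oxocyclohex-2-en-1-yl]propanedioate | COC(=O)C(C)(C(=O)OC)[C@@H]1CCC(=O)C=C1C | intermediate
7 | dimethyl 2-[(1S)-3-bromo-2-methyl-4-oxocyclohex-2-en-1-yl]-2-methylpropanedioate | COC(=O)C(C)(C(=O)OC)[C@@H]1CCC(=O)C(Br)=C1C | intermediate
8 | 2-methyl-2-vinyl-1,3-dioxolane | C=CC1(C)OCCO1 | starting material
9 | 9-[2-(2-methyl-1,3-dioxolan-2-yl)ethyl]-9-borabicyclo[3.3.1]nonane | CC1(CCB2C3CCCC2CCC3)OCCO1 | intermediate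
10 | dimethyl 2-methyl-2-[(1R)-2-methyl-3-[2-(2-methyl-1,3-dioxolan-2-yl)ethyl]-4-oxocyclohex-2-en-1-yl]propanedioate | COC(=O)C(C)(C(=O)OC)[C@@H]1CCC(=O)C(CCC2(C)OCCO2)=C1C | intermediate
11 | dimethyl 2-methyl-2-[(1R,3R)-2-methylidene-3-[2-(2-methyl-1,3-dioxolan-2-yl)ethyl]-4-oxocyclohexyl]propanedioate | COC(=O)C(C)(C(=O)OC)[C@@H]1CCC(=O)[C@H](CCC2(C)OCCO2)C1=C | intermediate
12 | 2-[(1R,3R)-4-hydroxy-2-methylidene-3-[2-(2-methyl-1,3-dioxolan-2-yl)ethyl]cyclohexyl]-2-methylpropane-1,3-diol (C8 carbinol epimers) | OCC(C)(CO)[C@@H]1CCC(O)[C@H](CCC2(C)OCCO2)C1=C | intermediate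
13 | 2-methyl-2-[(1R,3R)-2-methylidene-3-[2-(2-methyl-1,3-dioxolan-2-yl)ethyl]-4-oxocyclohexyl]propanedial | O=CC(C)(C=O)[C@@H]1CCC(=O)[C@H](CCC2(C)OCCO2)C1=C | intermediate
14 | phenyl vinyl sulfone | C=CS(=O)(=O)c1ccccc1 | starting material
15 | 3β-hydroxy-8-oxo-2α-(phenylsulfonyl)-13,13-(ethylenedioxy)-14,15,17-trinorlabdan-19-al | O=C1CC[C@@H]2[C@](C)(C[C@@H](S(=O)(=O)c3ccccc3)[C@H](O)[C@]2(C)C=O)[C@H]1CCC4(C)OCCO4 | intermediate
16 | 3β-hydroxy-8-oxo-2α-(phenylsulfonyl)-13,13-(ethylenedioxy)-14,15,17-trinorlabdan-19-oic acid | O=C1CC[C@@H]2[C@](C)(C[C@@H](S(=O)(=O)c3ccccc3)[C@H](O)[C@]2(C)C(=O)O)[C@H]1CCC4(C)OCCO4 | intermediate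
17 | 3β-hydroxy-8-oxo-13,13-(ethylenedioxy)-14,15,17-trinorlabdan-19-oic acid | O=C1CC[C@@H]2[C@](C)(CC[C@H](O)[C@]2(C)C(=O)O)[C@H]1CCC3(C)OCCO3 | intermediate
18 | 3β-hydroxy-13,13-(ethylenedioxy)-14,15-dinorlabd-8(17)-en-19-oic acid | C=C1CC[C@@H]2[C@](C)(CC[C@H](O)[C@]2(C)C(=O)O)[C@H]1CCC3(C)OCCO3 | intermediate
19 | 3β-hydroxy-13-oxo-14,15-dinorlabd-8(17)-en-19-oic acid | C=C1CC[C@@H]2[C@](C)(CC[C@H](O)[C@]2(C)C(=O)O)[C@H]1CCC(C)=O | intermediate
20 | triethyl phosphonoacetate | CCOC(=O)CP(=O)(OCC)OCC | starting material
21 | 15-ethyl hydrogen (13E)-3β-hydroxylabda-8(17),13-diene-15,19-dioate | C=C1CC[C@@H]2[C@](C)(CC[C@H](O)[C@]2(C)C(=O)O)[C@H]1CC/C(C)=C/C(=O)OCC | intermediate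
22 | (13E)-3β-hydroxylabda-8(17),13-diene-15,19-dioic acid | C=C1CC[C@@H]2[C@](C)(CC[C@H](O)[C@]2(C)C(=O)O)[C@H]1CC/C(C)=C/C(=O)O | intermediate
23 | 3β-acetoxy-agathic acid | C=C1CC[C@@H]2[C@](C)(CC[C@H](OC(C)=O)[C@]2(C)C(=O)O)[C@H]1CC/C(C)=C/C(=O)O | target

Total step count: 16. Longest linear sequence: 16 steps (1 to 23; 4, 8, 14 and 20 are purchased).

Steps most likely to fail

Step 10 (labelled step). The sulfonyl-stabilised adduct may be quenched by hydrogen-atom capture or protonation before ring closure, and discrimination between the two formyl groups or between the two faces of the C10 radical may be poor. Fallback with known chemistry, from 13 back to 17: the same iron-hydride annulation is run with acrolein, an enal partner of the established class (Fe(acac)3, PhSiH3, EtOH/ethylene glycol), and should give 2α-formyl-3β-hydroxy-8-oxo-13,13-(ethylenedioxy)-14,15,17-trinorlabdan-19-al F1. Pinnick oxidation of both formyl groups gives 3β-hydroxy-8-oxo-13,13-(ethylenedioxy)-14,15,17-trinorlabdane-2α,19-dioic acid F2. Only the unhindered C2 acid is converted with N-hydroxypyridine-2-thione and dicyclohexylcarbodiimide into the Barton ester of the C2 acid F3, because the axial neopentyl C19 acid does not esterify under these conditions. Barton reductive decarboxylation (visible light, t-BuSH) then gives 17, and steps 11 and 12 are not needed.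

Step 7. Proton loss at C5 instead of C20 would erode the C5 stereocentre or give the endocyclic alkene, and re-conjugation or poor facial selectivity of the C9 protonation may occur. Fallback, from 10 back to 11: soft enolisation (TBSOTf, Et3N, CH2Cl2, −78 to 0 °C) removes the accessible C20 proton without a free base and gives the cross-conjugated tert-butyldimethylsilyl dienol ether F4. Fluoride-triggered protodesilylation in the presence of acetic acid (TBAF, AcOH, THF, −78 °C) protonates the dienolate kinetically at C9 and returns to 11. A wrong C9 epimer is not fatal, since C9 equilibrates next to the C8 ketone in step 13.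

Step 3. Ionisation of the 2-methyl-substituted carbonate may be slow and the enantiotopic termini poorly discriminated with the hindered nucleophile. Fallback, from 1 back to 5: Corey–Bakshi–Shibata reduction (oxazaborolidine antipode that gives the S alcohol, BH3·SMe2) gives (S)-2-methylcyclohex-2-en-1-ol F5. Acylation with methyl 3-chloro-2-methyl-3-oxopropanoate and pyridine gives methyl (1S)-2-methylcyclohex-2-en-1-yl 2-methylpropanedioate F6. Ireland–Claisen rearrangement (LiHMDS, Me3SiCl, THF, −78 °C to rt) transfers the carbinol chirality suprafacially to the ring carbon and gives 3-methoxy-2-methyl-2-[(1R)-2-methylcyclohex-2-en-1-yl]-3-oxopropanoic acid F7. Methylation with trimethylsilyldiazomethane returns to 5; steps 1 to 3 are replaced.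

Further compounds
F1 | step 10 | 2α-formyl-3β-hydroxy-8-oxo-13,13-(ethylenedioxy)-14,15,17-trinorlabdan-19-al | O=C1CC[C@@H]2[C@](C)(C[C@@H](C=O)[C@H](O)[C@]2(C)C=O)[C@H]1CCC4(C)OCCO4
F2 | step 10 | 3β-hydroxy-8-oxo-13,13-(ethylenedioxy)-14,15,17-trinorlabdane-2α,19-dioic acid | O=C1CC[C@@H]2[C@](C)(C[C@@H](C(=O)O)[C@H](O)[C@]2(C)C(=O)O)[C@H]1CCC4(C)OCCO4
F3 | step 10 | Barton ester of the C2 acid (2-thioxopyridin-1(2H)-yl ester) | O=C1CC[C@@H]2[C@](C)(C[C@@H](C(=O)ON3C=CC=CC3=S)[C@H](O)[C@]2(C)C(=O)O)[C@H]1CCC4(C)OCCO4
F4 | step 7 | tert-butyldimethylsilyl dienol ether of 10 (C8 silyl enol ether with C10 methylidene) | CC(C)(C)[Si](C)(C)OC1=C(CCC2(C)OCCO2)C(=C)[C@H](C(C)(C(=O)OC)C(=O)OC)CC1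
F5 | step 3 | (S)-2-methylcyclohex-2-en-1-ol | CC1=CCCC[C@@H]1O
F6 | step 3 | methyl (1S)-2-methylcyclohex-2-en-1-yl 2-methylpropanedioate | CC1=CCCC[C@@H]1OC(=O)C(C)C(=O)OC
F7 | step 3 | 3-methoxy-2-methyl-2-[(1R)-2-methylcyclohex-2-en-1-yl]-3-oxopropanoic acid (epimers at the malonate carbon) | COC(=O)C(C)(C(=O)O)[C@@H]1CCCC=C1C
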